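**Retrosynthetic overview**
1. Target 36 comes from cycloalkyne 34 (C11≡C12) by hydroxyl-directed trans-hydrostannation and methyl-Stille coupling, which build the (E)-C11=C12(Me) unit last; the C5 acetate is put on just before, while C13-OH is silylated.
2. The only ring, the 14-membered carbocycle, is closed by ring-closing alkyne metathesis of diyne 30 (bond C11–C12).
3. Diyne 30 comes from ynone 25: C13 by ketoreductase reduction, the acrylate from a malonate, and C1 by organocatalytic Michael addition of dimethyl malonate to enal 21.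
4. Enal 21 comes from epoxide 9 by vinyl-Grignard opening (C2–C3), propynylation of the C10 allylic bromide (C10–C11), then hydroboration, oxidation and Wittig homologation.
5. Epoxide 9 comes from geraniol: allylic oxidation, Sharpless epoxidation (C4, C5), then carbonate-participated inversion at C4.

Assumption: ring atoms are numbered C1–C14 in the order of the target SMILES (C1 carries the acrylate, C4 Me/OH, C5 OAc, C8=C9, C11=C12, C13 OH); the target is then (1R,4R,5S,13S,8E,11E), and these locants are used for all intermediates.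

**Step 1**
Reactants: 1 geraniol
Product: 2 geranyl TBDPS ether
Conditions: TBDPSCl (1.1 equiv), imidazole (2 equiv), DMF, 0 °C → rt
Reagents that add atoms: tert-butyl(chloro)diphenylsilane, CC(C)(C)[Si](Cl)(c1ccccc1)c1ccccc1
Why: Imidazole-promoted silylation of the primary allylic alcohol gives a robust ether whose allylic oxygen also deactivates the C8=C9 olefin toward the later oxidations.

**Step 2**
Reactants: 2 geranyl TBDPS ether
Product: 3 (2E,6E)-8-silyloxy-2,6-dimethylocta-2,6-dien-1-ol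
Conditions: SeO2 (0.1 equiv), t-BuOOH (3 equiv), salicylic acid (0.1 equiv), CH2Cl2, rt
Reagents that add atoms: tert-butyl hydroperoxide, CC(C)(C)OO
Why: Catalytic SeO2 allylic oxidation (ene reaction then 2,3-sigmatropic shift) attacks the (E)-methyl of the electron-richer terminal olefin and gives the (E)-allylic alcohol.

**Step 3**
Reactants: 3 allylic alcohol
Product: 4 (2S,3S)-epoxy alcohol
Conditions: Ti(OiPr)4 (0.1 equiv), L-(+)-diethyl tartrate (0.12 equiv), t-BuOOH (2 equiv), 4 Å MS, CH2Cl2, −20 °C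
Reagents that add atoms: tert-butyl hydroperoxide, CC(C)(C)OO
Why: Sharpless asymmetric epoxidation; the titanium–tartrate catalyst delivers oxygen to one face of the (E)-2-methylallylic alcohol only, setting C4 and C5 as the (2S,3S)-epoxide (first stereocentres) and leaving the C8=C9 olefin alone.

**Step 4**
Reactants: 4 epoxy alcohol
Product: 5 tert-butyl carbonate of 4
Conditions: Boc2O (1.5 equiv), 1-methylimidazole (0.2 equiv), toluene, 0 °C → rt
Reagents that add atoms: di-tert-butyl dicarbonate, CC(C)(C)OC(=O)OC(=O)OC(C)(C)C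
Why: O-acylation places an internal carbonyl nucleophile on the C3 oxygen for the next step.

**Step 5**
Reactants: 5 tert-butyl carbonate
Product: 6 cyclic carbonate (C3-O/C4-O) with free C5-OH
Conditions: BF3·OEt2 (0.3 equiv), CH2Cl2, −78 → −40 °C, then Et3N
Reagents that add atoms: none
Why: Lewis-acid-triggered 5-exo opening of the epoxide by the carbonate carbonyl oxygen (neighbouring-group participation, loss of isobutene) occurs at tertiary C4 with inversion, turning the (4S,5S)-epoxide into the (4R,5S) erythro array with the C5–O bond untouched.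

**Step 6**
Reactants: 6 cyclic carbonate
Product: 7 (2R,3S)-1,2,3-triol
Conditions: K2CO3 (0.2 equiv), MeOH, 0 °C → rt
Reagents that add atoms: none
Why: Base-catalysed transesterification of the strained five-membered carbonate frees the triol without touching the silyl ether or any stereocentre.

**Step 7**
Reactants: 7 triol
Product: 8 primary tosylate
Conditions: TsCl (1.1 equiv), Et3N (1.5 equiv), Bu2SnO (0.02 equiv), CH2Cl2, 0 °C
Reagents that add atoms: 4-toluenesulfonyl chloride, Cc1ccc(cc1)S(Cl)(=O)=O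
Why: Stannylene-accelerated sulfonylation is selective for the primary hydroxyl of the 1,2-diol over the secondary and tertiary ones.

**Step 8**
Reactants: 8 primary tosylate
Product: 9 terminal (2R)-epoxide with free (S)-C5-OH
Conditions: K2CO3 (2 equiv), MeOH, 0 °C
Reagents that add atoms: none
Why: Intramolecular Williamson displacement by the tertiary alkoxide closes the 2,2-disubstituted epoxide at C3, so neither the C4–O nor the C5–O bond is broken.

**Step 9**
Reactants: 9 epoxy alcohol; 10 vinylmagnesium bromide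
Product: 11 homoallylic (4R,5S)-diol
Conditions: 10 (3 equiv), CuI (0.1 equiv), THF, −30 → 0 °C, then H2O
Reagents that add atoms: none
Why: Copper-catalysed Grignard opening of the epoxide at its CH2 terminus (SN2) forms the C2–C3 bond and regenerates the tertiary C4 alcohol with unchanged configuration, one equivalent of Grignard being consumed by the free hydroxyl.

**Step 10**
Reactants: 11 diol
Product: 12 C4/C5 acetonide
Conditions: 2,2-dimethoxypropane (5 equiv), PPTS (0.05 equiv), CH2Cl2, rt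
Reagents that add atoms: 2,2-dimethoxypropane, COC(C)(C)OC
Why: Acid-catalysed transketalisation protects the tertiary/secondary diol as one isopropylidene acetal.

**Step 11**
Reactants: 12 silyl ether
Product: 13 C10 allylic alcohol
Conditions: TBAF (1.2 equiv), THF, 0 °C → rt
Reagents that add atoms: none
Why: Fluoride-driven desilylation frees the primary allylic alcohol while the acetonide is inert.

**Step 12**
Reactants: 13 allylic alcohol
Product: 14 C10 allylic bromide
Conditions: CBr4 (1.3 equiv), PPh3 (1.3 equiv), CH2Cl2, −20 → 0 °C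
Reagents that add atoms: carbon tetrabromide, BrC(Br)(Br)Br
Why: Appel reaction converts the primary allylic alcohol to the bromide under neutral conditions by SN2 on the oxyphosphonium ion, without allylic transposition or loss of the E geometry.

**Step 13**
Reactants: 14 allylic bromide; 15 prop-1-yn-1-ylmagnesium bromide
Product: 16 skipped enyne
Conditions: 15 (1.5 equiv), CuI (0.05 equiv), THF, 0 °C → rt
Reagents that add atoms: none
Why: Copper-catalysed α-selective (SN2) alkynylation of the primary allylic bromide forms C10–C11, the fully substituted γ-carbon disfavouring SN2′ attack and the E olefin being retained.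

**Step 14**
Reactants: 16 terminal alkene
Product: 18 C1 primary alcohol, via alkyl-9-BBN adduct 17 (not isolated)
Conditions: 9-borabicyclo[3.3.1]nonane (1.2 equiv), THF, 0 °C → rt; then NaOH (aq), H2O2, 0 °C
Reagents that add atoms: hydrogen peroxide, OO
Why: Hydroboration–oxidation with the bulky borane is anti-Markovnikov and selective for the monosubstituted alkene over the trisubstituted alkene and the internal alkyne.

**Step 15**
Reactants: 18 primary alcohol
Product: 19 C1 aldehyde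
Conditions: Dess–Martin periodinane (1.3 equiv), CH2Cl2, 0 °C → rt
Reagents that add atoms: none
Why: Dess–Martin oxidation stops cleanly at the aldehyde and tolerates the acetonide, alkene and alkyne.

**Step 16**
Reactants: 19 aldehyde; 20 (triphenylphosphoranylidene)acetaldehyde
Product: 21 (E)-enal
Conditions: 20 (1.3 equiv), toluene, 80 °C
Reagents that add atoms: none
Why: Wittig olefination with the stabilised formyl ylide gives the (E)-enal (C1=C14–C13HO), the conjugated product being less electrophilic than the starting aldehyde.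

**Step 17**
Reactants: 21 enal; 22 dimethyl malonate
Product: 23 (1R)-Michael adduct aldehyde
Conditions: 22 (2 equiv), (S)-2-{bis[3,5-bis(trifluoromethyl)phenyl][(trimethylsilyl)oxy]methyl}pyrrolidine (0.1 equiv), EtOH, 0 °C
Reagents that add atoms: none
Why: Iminium-ion organocatalytic Michael addition; the bulky diaryl(silyloxy)methyl group of the (S)-catalyst blocks one face of the E-iminium ion and malonate adds to the other, setting C1 as R.

**Step 18**
Reactants: 23 aldehyde; 15 prop-1-yn-1-ylmagnesium bromide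
Product: 24 propargylic alcohols (both C13 epimers)
Conditions: 15 (2.2 equiv), THF, −78 °C, then H2O (pH 7 buffer) at −78 °C
Reagents that add atoms: none
Why: Grignard 1,2-addition to the aldehyde after the first equivalent has masked the malonate as its unreactive magnesium enolate; no stereocontrol is sought because C13 is reset in steps 19 and 20.

**Step 19**
Reactants: 24 propargylic alcohols
Product: 25 ynone
Conditions: Dess–Martin periodinane (1.5 equiv), CH2Cl2, 0 °C
Reagents that add atoms: none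
Why: Dess–Martin oxidation gives the alkynyl ketone under non-basic conditions, avoiding retro-Michael loss of malonate or its addition to the ynone.

**Step 20**
Reactants: 25 ynone
Product: 26 (13S)-propargylic alcohol
Conditions: ketoreductase (S-selective, NADPH-dependent alcohol dehydrogenase class), NADP+ (cat.), i-PrOH (10 vol%), phosphate buffer pH 7.0, DMSO (10 vol%), 30 °C
Reagents that add atoms: none
Why: Enzymatic carbonyl reduction with cofactor recycling from isopropanol delivers hydride to one face of the ketone to give the 13S alcohol under catalyst control, at neutral pH that the base-sensitive β-malonyl ynone tolerates.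

**Step 21**
Reactants: 26 propargylic alcohol
Product: 27 C13 TBDPS ether
Conditions: TBDPSCl (1.5 equiv), imidazole (3 equiv), DMAP (0.1 equiv), DMF, rt
Reagents that add atoms: tert-butyl(chloro)diphenylsilane, CC(C)(C)[Si](Cl)(c1ccccc1)c1ccccc1
Why: Silylation blocks C13-OH so that it cannot lactonise onto the esters and so that C5 can later be acetylated selectively.

**Step 22**
Reactants: 27 malonate diester
Product: 28 malonic half-ester
Conditions: KOH (1.05 equiv), MeOH/THF/H2O, 0 °C → rt; then 1 M HCl to pH 3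
Reagents that add atoms: potassium hydroxide, [K+].[OH-]
Why: Monosaponification stops after one ester because the carboxylate formed deactivates the second ester toward hydroxide.

**Step 23**
Reactants: 28 half-ester
Product: 30 acrylate diyne, via Mannich base 29 (not isolated)
Conditions: paraformaldehyde (5 equiv), Et2NH (1.5 equiv), THF, 65 °C
Reagents that add atoms: formaldehyde, C=O
Why: Mannich reaction of the half-ester followed by decarboxylative elimination of the amine gives the 2-substituted methyl acrylate without touching the adjacent C1 stereocentre.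

**Step 24**
Reactants: 30 diyne
Product: 31 14-membered cycloalkyne
Conditions: Mo(≡CC6H4OMe-4)(OSiPh3)3 (0.1 equiv), 5 Å MS, toluene (2 mM), 60 °C
Reagents that add atoms: none
Why: Ring-closing alkyne metathesis joins C11 and C12, driven by trapping of but-2-yne in the sieves; the silanolate-ligated molybdenum alkylidyne tolerates the ester, acrylate, alkene, acetal and silyl ether.

**Step 25**
Reactants: 31 acetonide
Product: 32 C4/C5 diol
Conditions: AcOH/H2O/THF (3:1:1), 45 °C
Reagents that add atoms: none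
Why: Acid-catalysed acetal hydrolysis frees the diol while the TBDPS ether, acrylate and cycloalkyne survive.

**Step 26**
Reactants: 32 diol
Product: 33 C5 acetate
Conditions: Ac2O (3 equiv), pyridine, DMAP (0.1 equiv), CH2Cl2, 0 °C → rt
Reagents that add atoms: acetic anhydride, CC(=O)OC(C)=O
Why: DMAP-catalysed acylation takes the only free secondary hydroxyl, the tertiary C4-OH being too hindered to react.

**Step 27**
Reactants: 33 silyl ether
Product: 34 macrocyclic propargylic alcohol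
Conditions: HF·pyridine, pyridine, THF, 0 °C → rt
Reagents that add atoms: none
Why: Desilylation with buffered HF is non-basic, so the acetate does not migrate and C13-OH does not lactonise onto the acrylate.

**Step 28**
Reactants: 34 propargylic alcohol
Product: 35 (11Z)-12-tributylstannyl diene
Conditions: [Cp*RuCl]4 (0.03 equiv), Bu3SnH (1.2 equiv), CH2Cl2, rt
Reagents that add atoms: tributyltin hydride, CCCC[SnH](CCCC)CCCC
Why: Ruthenium-catalysed trans-hydrostannation directed by the free propargylic hydroxyl places tin on proximal C12 and hydrogen anti on C11, fixing the olefin geometry.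

**Step 29**
Reactants: 35 alkenylstannane
Product: 36 CNP0201062.1 (target)
Conditions: MeI (10 equiv), copper thiophene-2-carboxylate Cu(O2CC4H3S) (1.5 equiv), [Bu4N][Ph2PO2] (1.6 equiv), Pd(PPh3)4 (0.1 equiv), DMF, rt
Reagents that add atoms: iodomethane, CI
Why: Copper-assisted Stille-type C-methylation replaces tin by methyl with retention, giving the (E)-C11=C12(Me) olefin with the free allylic C13-OH.

**Compound list**
1 | geraniol, (2E)-3,7-dimethylocta-2,6-dien-1-ol | CC(C)=CCC/C(C)=C/CO | starting material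
2 | tert-butyl{[(2E)-3,7-dimethylocta-2,6-dien-1-yl]oxy}diphenylsilane | CC(C)=CCC/C(C)=C/CO[Si](c1ccccc1)(c1ccccc1)C(C)(C)C | intermediate
3 | (2E,6E)-8-[(tert-butyldiphenylsilyl)oxy]-2,6-dimethylocta-2,6-dien-1-ol | OC/C(C)=C/CC/C(C)=C/CO[Si](c1ccccc1)(c1ccccc1)C(C)(C)C | intermediate
4 | {(2S,3S)-3-[(3E)-5-[(tert-butyldiphenylsilyl)oxy]-3-methylpent-3-en-1-yl]-2-methyloxiran-2-yl}methanol | OC[C@]1(C)O[C@H]1CC/C(C)=C/CO[Si](c2ccccc2)(c2ccccc2)C(C)(C)C | intermediate
5 | tert-butyl {(2S,3S)-3-[(3E)-5-[(tert-butyldiphenylsilyl)oxy]-3-methylpent-3-en-1-yl]-2-methyloxiran-2-yl}methyl carbonate | CC(C)(C)OC(=O)OC[C@]1(C)O[C@H]1CC/C(C)=C/CO[Si](c2ccccc2)(c2ccccc2)C(C)(C)C | intermediate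
6 | (4R)-4-[(1S,4E)-6-[(tert-butyldiphenylsilyl)oxy]-1-hydroxy-4-methylhex-4-en-1-yl]-4-methyl-1,3-dioxolan-2-one | O=C1OC[C@@](C)(O1)[C@@H](O)CC/C(C)=C/CO[Si](c2ccccc2)(c2ccccc2)C(C)(C)C | intermediate
7 | (2R,3S,6E)-8-[(tert-butyldiphenylsilyl)oxy]-2,6-dimethyloct-6-ene-1,2,3-triol | OC[C@@](C)(O)[C@@H](O)CC/C(C)=C/CO[Si](c1ccccc1)(c1ccccc1)C(C)(C)C | intermediate
8 | (2R,3S,6E)-8-[(tert-butyldiphenylsilyl)oxy]-2,3-dihydroxy-2,6-dimethyloct-6-en-1-yl 4-methylbenzenesulfonate | Cc1ccc(cc1)S(=O)(=O)OC[C@@](C)(O)[C@@H](O)CC/C(C)=C/CO[Si](c2ccccc2)(c2ccccc2)C(C)(C)C | intermediate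
9 | (1S,4E)-6-[(tert-butyldiphenylsilyl)oxy]-4-methyl-1-[(2R)-2-methyloxiran-2-yl]hex-4-en-1-ol | C[C@@]1(CO1)[C@@H](O)CC/C(C)=C/CO[Si](c2ccccc2)(c2ccccc2)C(C)(C)C | intermediate
10 | vinylmagnesium bromide (ethenylmagnesium bromide) | C=C[Mg]Br | starting material
11 | (2E,6S,7R)-1-[(tert-butyldiphenylsilyl)oxy]-3,7-dimethyldeca-2,9-diene-6,7-diol (C4 R, C5 S) | C=CC[C@@](C)(O)[C@@H](O)CC/C(C)=C/CO[Si](c1ccccc1)(c1ccccc1)C(C)(C)C | intermediate
12 | (4R,5S)-5-[(3E)-5-[(tert-butyldiphenylsilyl)oxy]-3-methylpent-3-en-1-yl]-2,2,4-trimethyl-4-(prop-2-en-1-yl)-1,3-dioxolane | C=CC[C@@]1(C)OC(C)(C)O[C@H]1CC/C(C)=C/CO[Si](c2ccccc2)(c2ccccc2)C(C)(C)C | intermediate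
13 | (2E)-3-methyl-5-[(4S,5R)-2,2,5-trimethyl-5-(prop-2-en-1-yl)-1,3-dioxolan-4-yl]pent-2-en-1-ol (C4 R, C5 S) | C=CC[C@@]1(C)OC(C)(C)O[C@H]1CC/C(C)=C/CO | intermediate
14 | (4R,5S)-5-[(3E)-5-bromo-3-methylpent-3-en-1-yl]-2,2,4-trimethyl-4-(prop-2-en-1-yl)-1,3-dioxolane | C=CC[C@@]1(C)OC(C)(C)O[C@H]1CC/C(C)=C/CBr | intermediate
15 | prop-1-yn-1-ylmagnesium bromide | CC#C[Mg]Br | starting material
16 | (4R,5S)-2,2,4-trimethyl-5-[(3E)-3-methyloct-3-en-6-yn-1-yl]-4-(prop-2-en-1-yl)-1,3-dioxolane | C=CC[C@@]1(C)OC(C)(C)O[C@H]1CC/C(C)=C/CC#CC | intermediate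
17 | 9-(3-{(4R,5S)-2,2,4-trimethyl-5-[(3E)-3-methyloct-3-en-6-yn-1-yl]-1,3-dioxolan-4-yl}propyl)-9-borabicyclo[3.3.1]nonane | C1CCC2CCCC1B2CCC[C@@]3(C)OC(C)(C)O[C@H]3CC/C(C)=C/CC#CC | intermediate
18 | 3-{(4R,5S)-2,2,4-trimethyl-5-[(3E)-3-methyloct-3-en-6-yn-1-yl]-1,3-dioxolan-4-yl}propan-1-ol | OCCC[C@@]1(C)OC(C)(C)O[C@H]1CC/C(C)=C/CC#CC | intermediate
19 | 3-{(4R,5S)-2,2,4-trimethyl-5-[(3E)-3-methyloct-3-en-6-yn-1-yl]-1,3-dioxolan-4-yl}propanal | O=CCC[C@@]1(C)OC(C)(C)O[C@H]1CC/C(C)=C/CC#CC | intermediate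
20 | (triphenylphosphoranylidene)acetaldehyde | O=CC=P(c1ccccc1)(c1ccccc1)c1ccccc1 | starting material
21 | (2E)-5-{(4R,5S)-2,2,4-trimethyl-5-[(3E)-3-methyloct-3-en-6-yn-1-yl]-1,3-dioxolan-4-yl}pent-2-enal | O=C/C=C/CC[C@@]1(C)OC(C)(C)O[C@H]1CC/C(C)=C/CC#CC | intermediate
22 | dimethyl malonate (dimethyl propanedioate) | COC(=O)CC(=O)OC | starting material
23 | dimethyl 2-[(3R)-1-oxo-5-{(4R,5S)-2,2,4-trimethyl-5-[(3E)-3-methyloct-3-en-6-yn-1-yl]-1,3-dioxolan-4-yl}pentan-3-yl]propanedioate (C1 R) | COC(=O)C(C(=O)OC)[C@@H](CC=O)CC[C@@]1(C)OC(C)(C)O[C@H]1CC/C(C)=C/CC#CC | intermediate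
24 | dimethyl 2-[(3R,5RS)-5-hydroxy-1-{(4R,5S)-2,2,4-trimethyl-5-[(3E)-3-methyloct-3-en-6-yn-1-yl]-1,3-dioxolan-4-yl}oct-6-yn-3-yl]propanedioate (both C13 epimers) | COC(=O)C(C(=O)OC)[C@@H](CC(O)C#CC)CC[C@@]1(C)OC(C)(C)O[C@H]1CC/C(C)=C/CC#CC | intermediate
25 | dimethyl 2-[(3R)-5-oxo-1-{(4R,5S)-2,2,4-trimethyl-5-[(3E)-3-methyloct-3-en-6-yn-1-yl]-1,3-dioxolan-4-yl}oct-6-yn-3-yl]propanedioate | COC(=O)C(C(=O)OC)[C@@H](CC(=O)C#CC)CC[C@@]1(C)OC(C)(C)O[C@H]1CC/C(C)=C/CC#CC | intermediate
26 | dimethyl 2-[(3R,5S)-5-hydroxy-1-{(4R,5S)-2,2,4-trimethyl-5-[(3E)-3-methyloct-3-en-6-yn-1-yl]-1,3-dioxolan-4-yl}oct-6-yn-3-yl]propanedioate (C1 R, C13 S) | COC(=O)C(C(=O)OC)[C@@H](C[C@H](O)C#CC)CC[C@@]1(C)OC(C)(C)O[C@H]1CC/C(C)=C/CC#CC | intermediate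
27 | dimethyl 2-[(3R,5S)-5-[(tert-butyldiphenylsilyl)oxy]-1-{(4R,5S)-2,2,4-trimethyl-5-[(3E)-3-methyloct-3-en-6-yn-1-yl]-1,3-dioxolan-4-yl}oct-6-yn-3-yl]propanedioate | COC(=O)C(C(=O)OC)[C@@H](C[C@H](O[Si](c2ccccc2)(c2ccccc2)C(C)(C)C)C#CC)CC[C@@]1(C)OC(C)(C)O[C@H]1CC/C(C)=C/CC#CC | intermediate
28 | 2-[(3R,5S)-5-[(tert-butyldiphenylsilyl)oxy]-1-{(4R,5S)-2,2,4-trimethyl-5-[(3E)-3-methyloct-3-en-6-yn-1-yl]-1,3-dioxolan-4-yl}oct-6-yn-3-yl]-3-methoxy-3-oxopropanoic acid (both epimers at the malonate carbon) | OC(=O)C(C(=O)OC)[C@@H](C[C@H](O[Si](c2ccccc2)(c2ccccc2)C(C)(C)C)C#CC)CC[C@@]1(C)OC(C)(C)O[C@H]1CC/C(C)=C/CC#CC | intermediate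
29 | 2-[(diethylamino)methyl]-2-[(3R,5S)-5-[(tert-butyldiphenylsilyl)oxy]-1-{(4R,5S)-2,2,4-trimethyl-5-[(3E)-3-methyloct-3-en-6-yn-1-yl]-1,3-dioxolan-4-yl}oct-6-yn-3-yl]-3-methoxy-3-oxopropanoic acid | CCN(CC)CC(C(=O)O)(C(=O)OC)[C@@H](C[C@H](O[Si](c2ccccc2)(c2ccccc2)C(C)(C)C)C#CC)CC[C@@]1(C)OC(C)(C)O[C@H]1CC/C(C)=C/CC#CC | intermediate
30 | methyl 2-[(3R,5S)-5-[(tert-butyldiphenylsilyl)oxy]-1-{(4R,5S)-2,2,4-trimethyl-5-[(3E)-3-methyloct-3-en-6-yn-1-yl]-1,3-dioxolan-4-yl}oct-6-yn-3-yl]prop-2-enoate | C=C(C(=O)OC)[C@@H](C[C@H](O[Si](c2ccccc2)(c2ccccc2)C(C)(C)C)C#CC)CC[C@@]1(C)OC(C)(C)O[C@H]1CC/C(C)=C/CC#CC | intermediate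
31 | methyl 2-[(1R,4R,5S,13S,8E)-13-[(tert-butyldiphenylsilyl)oxy]-4,5-(isopropylidenedioxy)-4,8-dimethylcyclotetradec-8-en-11-yn-1-yl]prop-2-enoate | C=C(C(=O)OC)[C@@H]1CC[C@@]2(C)OC(C)(C)O[C@H]2CC/C(C)=C/CC#C[C@@H](O[Si](c3ccccc3)(c3ccccc3)C(C)(C)C)C1 | intermediate
32 | methyl 2-[(1R,4R,5S,13S,8E)-13-[(tert-butyldiphenylsilyl)oxy]-4,5-dihydroxy-4,8-dimethylcyclotetradec-8-en-11-yn-1-yl]prop-2-enoate | C=C(C(=O)OC)[C@@H]1CC[C@@](C)(O)[C@@H](O)CC/C(C)=C/CC#C[C@@H](O[Si](c2ccccc2)(c2ccccc2)C(C)(C)C)C1 | intermediate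
33 | methyl 2-[(1R,4R,5S,13S,8E)-5-acetoxy-13-[(tert-butyldiphenylsilyl)oxy]-4-hydroxy-4,8-dimethylcyclotetradec-8-en-11-yn-1-yl]prop-2-enoate | C=C(C(=O)OC)[C@@H]1CC[C@@](C)(O)[C@@H](OC(C)=O)CC/C(C)=C/CC#C[C@@H](O[Si](c2ccccc2)(c2ccccc2)C(C)(C)C)C1 | intermediate
34 | methyl 2-[(1R,4R,5S,13S,8E)-5-acetoxy-4,13-dihydroxy-4,8-dimethylcyclotetradec-8-en-11-yn-1-yl]prop-2-enoate | C=C(C(=O)OC)[C@@H]1CC[C@@](C)(O)[C@@H](OC(C)=O)CC/C(C)=C/CC#C[C@@H](O)C1 | intermediate
35 | methyl 2-[(1R,4R,5S,13S,8E,11Z)-5-acetoxy-4,13-dihydroxy-4,8-dimethyl-12-(tributylstannyl)cyclotetradeca-8,11-dien-1-yl]prop-2-enoate | C=C(C(=O)OC)[C@@H]1CC[C@@](C)(O)[C@@H](OC(C)=O)CC/C(C)=C/C/C=C(\[Sn](CCCC)(CCCC)CCCC)[C@@H](O)C1 | intermediate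
36 | methyl 2-[(1R,4R,5S,13S,8E,11E)-5-acetoxy-4,13-dihydroxy-4,8,12-trimethylcyclotetradeca-8,11-dien-1-yl]prop-2-enoate (CNP0201062.1) | C=C(C(=O)OC)[C@@H]1CC[C@@](C)(O)[C@@H](OC(C)=O)CC/C(C)=C/C/C=C(\C)[C@@H](O)C1 | target

**Totals and risks**
Total step count: 29. Longest linear sequence: 29 steps (geraniol 1 to target 36; the route is fully linear).

The three steps most likely to fail:

Step 5 (carbonate-participated epoxide opening). The risk is capture of the developing tertiary C4 cation by the C8=C9 olefin (cation–olefin cyclisation) or partial loss of stereospecificity. The fallback sets out from 3 and moves the inversion to secondary C5 under non-cationic conditions. Sharpless epoxidation with D-(−)-diethyl tartrate gives the enantiomeric (2R,3R)-epoxy alcohol F1. Benzoic acid with Ti(OiPr)4 then opens it at C5, the carbon remote from the carbinol, with inversion, to give the (2R,3S)-diol 3-benzoate F2. Tosylation of the primary hydroxyl (TsCl, Et3N, Bu2SnO cat.) gives the tosylate benzoate F3, and K2CO3 in MeOH removes the benzoate and closes the epoxide. The route is rejoined at 9.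

Step 20 (ketoreductase reduction). The risk is poor acceptance or solubility of the large lipophilic ynone. The fallback sets out from aldehyde 23 and makes the C12–C13 bond and the C13 stereocentre in one event: catalytic asymmetric alkynylation with propyne (Me2Zn, the ProPhenol ligand enantiomer that delivers the alkynyl group to the Re face of the aldehyde, Ph3P=O additive, toluene, 0 °C). This bypasses 24 and 25, and the route is rejoined at 26.

Step 24 (ring-closing alkyne metathesis). The risk is slow closure next to the bulky silyl ether and interference by the acrylate, leading to oligomers. The fallback sets out from 27 and closes the ring before the acrylate exists. Alkyne metathesis of the malonate diyne under the same catalyst gives the macrocyclic malonate F4. KOH monosaponification gives the macrocyclic half-ester F5. Formaldehyde and Et2NH convert it through the macrocyclic Mannich base F6 into the acrylate, and the route is rejoined at 31.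

**Further compounds**
F1 | step 5 | {(2R,3R)-3-[(3E)-5-[(tert-butyldiphenylsilyl)oxy]-3-methylpent-3-en-1-yl]-2-methyloxiran-2-yl}methanol | OC[C@@]1(C)O[C@@H]1CC/C(C)=C/CO[Si](c2ccccc2)(c2ccccc2)C(C)(C)C
F2 | step 5 | (2R,3S,6E)-8-[(tert-butyldiphenylsilyl)oxy]-1,2-dihydroxy-2,6-dimethyloct-6-en-3-yl benzoate | OC[C@@](C)(O)[C@@H](OC(=O)c1ccccc1)CC/C(C)=C/CO[Si](c1ccccc1)(c1ccccc1)C(C)(C)C
F3 | step 5 | (2R,3S,6E)-8-[(tert-butyldiphenylsilyl)oxy]-2-hydroxy-2,6-dimethyl-1-{[(4-methylphenyl)sulfonyl]oxy}oct-6-en-3-yl benzoate | Cc1ccc(cc1)S(=O)(=O)OC[C@@](C)(O)[C@@H](OC(=O)c1ccccc1)CC/C(C)=C/CO[Si](c1ccccc1)(c1ccccc1)C(C)(C)C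
F0 | step 20 | none | none
F4 | step 24 | dimethyl 2-[(1R,4R,5S,13S,8E)-13-[(tert-butyldiphenylsilyl)oxy]-4,5-(isopropylidenedioxy)-4,8-dimethylcyclotetradec-8-en-11-yn-1-yl]propanedioate | COC(=O)C(C(=O)OC)[C@@H]1CC[C@@]2(C)OC(C)(C)O[C@H]2CC/C(C)=C/CC#C[C@@H](O[Si](c3ccccc3)(c3ccccc3)C(C)(C)C)C1
F5 | step 24 | 2-[(1R,4R,5S,13S,8E)-13-[(tert-butyldiphenylsilyl)oxy]-4,5-(isopropylidenedioxy)-4,8-dimethylcyclotetradec-8-en-11-yn-1-yl]-3-methoxy-3-oxopropanoic acid | OC(=O)C(C(=O)OC)[C@@H]1CC[C@@]2(C)OC(C)(C)O[C@H]2CC/C(C)=C/CC#C[C@@H](O[Si](c3ccccc3)(c3ccccc3)C(C)(C)C)C1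
F6 | step 24 | 2-[(diethylamino)methyl]-2-[(1R,4R,5S,13S,8E)-13-[(tert-butyldiphenylsilyl)oxy]-4,5-(isopropylidenedioxy)-4,8-dimethylcyclotetradec-8-en-11-yn-1-yl]-3-methoxy-3-oxopropanoic acid | CCN(CC)CC(C(=O)O)(C(=O)OC)[C@@H]1CC[C@@]2(C)OC(C)(C)O[C@H]2CC/C(C)=C/CC#C[C@@H](O[Si](c3ccccc3)(c3ccccc3)C(C)(C)C)C1
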